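**Retrosynthetic overview**
- The enal is made last by allylic oxidation of an isopropenyl group; the tiglate comes from an (R)-carbinol, itself from asymmetric transfer hydrogenation of the aryl methyl ketone.
- The isopropenyl acetate comes from a 2,3-cis diol (3-OH, tertiary side-chain OH) by acetylation and dehydration, the chemical counterpart of hydroxytremetone → tremetone.
- Key disconnection: the O1–C2 bond. The phenoxide opens a prenyl-derived epoxide 5-exo, as in the biosynthesis, but the side chain already carries the benzylic oxygen, so one erythro epoxy alcohol fixes C2 and C3 together (erythro → cis).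
- The erythro epoxy alcohol comes from Sharpless kinetic-resolution epoxidation of a racemic aryl(2-methylpropenyl)carbinol, made from a salicylaldehyde and an alkenyl bromide; the aldehyde comes from 4-hydroxyacetophenone.
- Ring order: the benzene ring is bought; the dihydrofuran ring is the only ring formed (step 5).

Assumption: the SMILES is read as the 2,3-cis (2S,3S) dihydrobenzofuran with a (1R)-1-acyloxyethyl group and an (E)-2-methylbut-2-enoate (tiglate); all three carbon building blocks are bought.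

**Route**

Step 1
Reactants: 1 4-hydroxyacetophenone
Product: 3 5-acetyl-2-hydroxybenzaldehyde, via hydroxymethylphenol 2 (not isolated)
Conditions: MgCl2, Et3N, (CH2O)n, MeCN, reflux; then 1 M HCl
Reagents that add atoms: paraformaldehyde (reacts as formaldehyde), C=O
Why: Casnati–Skattebøl ortho-formylation, in which the magnesium phenoxide directs hydroxymethylation to the only free ortho position type (para is blocked) and a second formaldehyde takes up hydride in an Oppenauer-type step; no stereocentre is formed.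

Step 2
Reactants: 3 5-acetyl-2-hydroxybenzaldehyde
Product: 4 5-acetyl-2-[(tert-butyldimethylsilyl)oxy]benzaldehyde
Conditions: TBSCl, imidazole, DMF, 0 °C → rt
Reagents that add atoms: tert-butyldimethylsilyl chloride, CC(C)(C)[Si](C)(C)Cl
Why: Standard silyl ether protection of the acidic phenol, chosen because fluoride later removes it under the very conditions of ring closure; no stereocentre is formed.

Step 3
Reactants: 4 5-acetyl-2-[(tert-butyldimethylsilyl)oxy]benzaldehyde; 5 1-bromo-2-methylprop-1-ene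
Product: 7 rac-1-[4-[(tert-butyldimethylsilyl)oxy]-3-(1-hydroxy-3-methylbut-2-en-1-yl)phenyl]ethanone, via alkenylchromium dichloride 6 (not isolated)
Conditions: CrCl2 (4 equiv), NiCl2 (2 mol %), DMF, rt; then H2O
Reagents that add atoms: none
Why: Nozaki–Hiyama–Kishi coupling, in which the alkenylchromium reagent adds to the aldehyde but not to the aryl methyl ketone and the neutral chromium alkoxide does not provoke silyl migration; the carbinol centre is made racemic on purpose.

Step 4
Reactants: 7 rac-1-[4-[(tert-butyldimethylsilyl)oxy]-3-(1-hydroxy-3-methylbut-2-en-1-yl)phenyl]ethanone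
Product: 8 1-[4-[(tert-butyldimethylsilyl)oxy]-3-[(S)-[(2S)-3,3-dimethyloxiran-2-yl](hydroxy)methyl]phenyl]ethanone
Conditions: Ti(OiPr)4 (20 mol %), L-(+)-DIPT (28 mol %), t-BuOOH (0.55 equiv), 4 Å MS, CH2Cl2, −20 °C
Reagents that add atoms: tert-butyl hydroperoxide, CC(C)(C)OO
Why: Katsuki–Sharpless asymmetric epoxidation run as a kinetic resolution: with L-(+)-DIPT the (R)-carbinol is epoxidised much faster than the (S)-carbinol and erythro-selectively, so the new epoxide CH is S and the carbinol carbon is S in the product (a priority change only), while the (S)-carbinol stays behind.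

Step 5
Reactants: 8 1-[4-[(tert-butyldimethylsilyl)oxy]-3-[(S)-[(2S)-3,3-dimethyloxiran-2-yl](hydroxy)methyl]phenyl]ethanone
Product: 10 1-[(2R,3S)-3-hydroxy-2-(2-hydroxypropan-2-yl)-2,3-dihydro-1-benzofuran-5-yl]ethanone (2,3-cis), via epoxy-alcohol phenoxide 9 (not isolated)
Conditions: Bu4NF (1.1 equiv), THF, 0 → 40 °C; then H2O
Reagents that add atoms: none
Why: Fluoride frees the phenoxide, which opens the epoxide at its secondary carbon in a 5-exo-tet SN2 reaction with inversion (the biosynthetic phenol/prenyl-epoxide closure), so the erythro epoxy alcohol gives the 2,3-cis ring with C3 untouched (3S) and C2 inverted (2R), and only the phenol is ionised so no Payne rearrangement competes.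

Step 6
Reactants: 10 1-[(2R,3S)-3-hydroxy-2-(2-hydroxypropan-2-yl)-2,3-dihydro-1-benzofuran-5-yl]ethanone
Product: 12 (2S,3S)-5-acetyl-2-(prop-1-en-2-yl)-2,3-dihydro-1-benzofuran-3-yl acetate, via hydroxy acetate 11 (not isolated)
Conditions: Ac2O (1.3 equiv), pyridine, DMAP (cat.), CH2Cl2, 0 °C → rt; then SOCl2 (3 equiv), −20 → 0 °C
Reagents that add atoms: acetic anhydride, CC(=O)OC(C)=O
Why: Acylation takes the secondary benzylic alcohol and leaves the tertiary one, whose chlorosulfite then undergoes pyridine-mediated E2 elimination toward a methyl group; no stereocentre is touched and C2 is named 2S only through a priority change.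

Step 7
Reactants: 12 (2S,3S)-5-acetyl-2-(prop-1-en-2-yl)-2,3-dihydro-1-benzofuran-3-yl acetate
Product: 13 (2S,3S)-5-[(1R)-1-hydroxyethyl]-2-(prop-1-en-2-yl)-2,3-dihydro-1-benzofuran-3-yl acetate
Conditions: RuCl[(R,R)-TsDPEN](p-cymene) (1 mol %), HCO2H/Et3N (5:2), EtOAc, 25 °C
Reagents that add atoms: none
Why: Noyori asymmetric transfer hydrogenation, in which the (R,R)-TsDPEN ruthenium hydride delivers hydride to the Si face of the aryl methyl ketone under catalyst control to give the (R)-carbinol, leaving the alkene and the acetate alone.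

Step 8
Reactants: 13 (2S,3S)-5-[(1R)-1-hydroxyethyl]-2-(prop-1-en-2-yl)-2,3-dihydro-1-benzofuran-3-yl acetate; 14 tiglic acid
Product: 16 (1R)-1-[(2S,3S)-3-acetoxy-2-(prop-1-en-2-yl)-2,3-dihydro-1-benzofuran-5-yl]ethyl (2E)-2-methylbut-2-enoate, via O-tigloylisourea 15 (not isolated)
Conditions: DCC, DMAP (cat.), CH2Cl2, 0 °C → rt
Reagents that add atoms: none
Why: Steglich esterification acylates the alcohol oxygen without breaking the C–O bond, so the (R)-centre is retained, and the thermodynamically favoured (E)-geometry of the tiglate is kept.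

Step 9
Reactants: 16 (1R)-1-[(2S,3S)-3-acetoxy-2-(prop-1-en-2-yl)-2,3-dihydro-1-benzofuran-5-yl]ethyl (2E)-2-methylbut-2-enoate
Product: 18 (1R)-1-[(2S,3S)-3-acetoxy-2-(3-oxoprop-1-en-2-yl)-2,3-dihydro-1-benzofuran-5-yl]ethyl (2E)-2-methylbut-2-enoate, via allylic alcohol 17 (not isolated)
Conditions: SeO2 (1.5 equiv), pyridine (cat.), 1,4-dioxane, 70 °C
Reagents that add atoms: selenium dioxide, O=[Se]=O
Why: Selenium dioxide allylic oxidation (ene reaction, then [2,3]-sigmatropic shift) attacks the methyl group of the 1,1-disubstituted alkene in preference to the CH at C2 and to the electron-poor tiglate, and the allylic alcohol is oxidised on to the enal in the same flask; no stereocentre is affected.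

**Compound list**

1 | 4-hydroxyacetophenone | CC(=O)c1ccc(O)cc1 | starting material
2 | 1-[4-hydroxy-3-(hydroxymethyl)phenyl]ethanone | CC(=O)c1ccc(O)c(CO)c1 | intermediate
3 | 5-acetyl-2-hydroxybenzaldehyde | CC(=O)c1ccc(O)c(C=O)c1 | intermediate
4 | 5-acetyl-2-[(tert-butyldimethylsilyl)oxy]benzaldehyde | CC(=O)c1ccc(O[Si](C)(C)C(C)(C)C)c(C=O)c1 | intermediate
5 | 1-bromo-2-methylprop-1-ene | CC(C)=CBr | starting material
6 | (2-methylprop-1-en-1-yl)chromium dichloride | CC(C)=C[Cr](Cl)Cl | intermediate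
7 | rac-1-[4-[(tert-butyldimethylsilyl)oxy]-3-(1-hydroxy-3-methylbut-2-en-1-yl)phenyl]ethanone | CC(C)=CC(O)c1cc(C(C)=O)ccc1O[Si](C)(C)C(C)(C)C | intermediate
8 | 1-[4-[(tert-butyldimethylsilyl)oxy]-3-[(S)-[(2S)-3,3-dimethyloxiran-2-yl](hydroxy)methyl]phenyl]ethanone | CC1(C)O[C@H]1[C@@H](O)c1cc(C(C)=O)ccc1O[Si](C)(C)C(C)(C)C | intermediate
9 | tetrabutylammonium 4-acetyl-2-[(S)-[(2S)-3,3-dimethyloxiran-2-yl](hydroxy)methyl]phenoxide | CC1(C)O[C@H]1[C@@H](O)c1cc(C(C)=O)ccc1[O-].CCCC[N+](CCCC)(CCCC)CCCC | intermediate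
10 | 1-[(2R,3S)-3-hydroxy-2-(2-hydroxypropan-2-yl)-2,3-dihydro-1-benzofuran-5-yl]ethanone | CC(C)(O)[C@@H]1Oc2ccc(C(C)=O)cc2[C@@H]1O | intermediate
11 | (2R,3S)-5-acetyl-2-(2-hydroxypropan-2-yl)-2,3-dihydro-1-benzofuran-3-yl acetate | CC(C)(O)[C@@H]1Oc2ccc(C(C)=O)cc2[C@@H]1OC(C)=O | intermediate
12 | (2S,3S)-5-acetyl-2-(prop-1-en-2-yl)-2,3-dihydro-1-benzofuran-3-yl acetate | C=C(C)[C@@H]1Oc2ccc(C(C)=O)cc2[C@@H]1OC(C)=O | intermediate
13 | (2S,3S)-5-[(1R)-1-hydroxyethyl]-2-(prop-1-en-2-yl)-2,3-dihydro-1-benzofuran-3-yl acetate | C=C(C)[C@@H]1Oc2ccc([C@@H](C)O)cc2[C@@H]1OC(C)=O | intermediate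
14 | tiglic acid, (2E)-2-methylbut-2-enoic acid | C/C=C(\C)C(=O)O | starting material
15 | O-[(2E)-2-methylbut-2-enoyl]-N,N'-dicyclohexylisourea | C/C=C(\C)C(=O)OC(=NC1CCCCC1)NC1CCCCC1 | intermediate
16 | (1R)-1-[(2S,3S)-3-acetoxy-2-(prop-1-en-2-yl)-2,3-dihydro-1-benzofuran-5-yl]ethyl (2E)-2-methylbut-2-enoate | C=C(C)[C@@H]1Oc2ccc([C@@H](C)OC(=O)/C(C)=C/C)cc2[C@@H]1OC(C)=O | intermediate
17 | (1R)-1-[(2S,3S)-3-acetoxy-2-(3-hydroxyprop-1-en-2-yl)-2,3-dihydro-1-benzofuran-5-yl]ethyl (2E)-2-methylbut-2-enoate | C=C(CO)[C@@H]1Oc2ccc([C@@H](C)OC(=O)/C(C)=C/C)cc2[C@@H]1OC(C)=O | intermediate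
18 | (1R)-1-[(2S,3S)-3-acetoxy-2-(3-oxoprop-1-en-2-yl)-2,3-dihydro-1-benzofuran-5-yl]ethyl (2E)-2-methylbut-2-enoate | C=C(C=O)[C@@H]1Oc2ccc([C@@H](C)OC(=O)/C(C)=C/C)cc2[C@@H]1OC(C)=O | target

**Totals**

Total step count: 9. Longest linear sequence: 9 steps (1 → 3 → 4 → 7 → 8 → 10 → 12 → 13 → 16 → 18).

**Three steps most likely to fail**

Step 4. The carbinol carries a methyl group cis to the carbinol carbon, a substrate class for which the Sharpless resolution is slower and less selective, and at most half of 7 can be used. A recrystallisation of diol 10 may be needed to reach full enantiopurity. Fallback: make the carbinol centre by asymmetric C–C bond formation instead of resolution. Setting out from 4 and 5, a Nozaki–Hiyama–Kishi coupling run with CrCl2 bound to a chiral oxazoline–sulfonamide ligand (NiCl2 cat., Et3N, THF; ligand enantiomer chosen for the R product) gives 1-[4-[(tert-butyldimethylsilyl)oxy]-3-[(1R)-1-hydroxy-3-methylbut-2-en-1-yl]phenyl]ethanone F1. F1 is then epoxidised to full conversion with Ti(OiPr)4/L-(+)-DIPT/t-BuOOH, now a matched erythro-selective epoxidation that leaves the minor enantiomer behind, and the sequence comes back to the route at 8.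

Step 6. The elimination may go toward C2–H (enol ether, then aromatisation to the benzofuran) or through a cation that lets O1 migrate (ring expansion to a chroman). Fallback: make the isopropenyl group by Peterson elimination inside the ring-closing cascade, so that no regiochemical choice exists. Setting out from 4, the alkenyl partner is changed to [(2E)-3-iodo-2-methylprop-2-en-1-yl]trimethylsilane F2, made from commercial trimethyl(prop-2-yn-1-yl)silane by Cp2ZrCl2/AlMe3 carboalumination and then I2. CrCl2/NiCl2 coupling of F2 to 4 gives rac-1-[4-[(tert-butyldimethylsilyl)oxy]-3-[(2E)-1-hydroxy-3-methyl-4-(trimethylsilyl)but-2-en-1-yl]phenyl]ethanone F3. The same L-(+)-DIPT resolution gives 1-[4-[(tert-butyldimethylsilyl)oxy]-3-[(S)-hydroxy[(2S,3R)-3-methyl-3-[(trimethylsilyl)methyl]oxiran-2-yl]methyl]phenyl]ethanone F4. Bu4NF then triggers, in one flask, desilylation of the phenol, 5-exo epoxide opening and Peterson elimination of the β-silyl alkoxide, giving 1-[(2S,3S)-3-hydroxy-2-(prop-1-en-2-yl)-2,3-dihydro-1-benzofuran-5-yl]ethanone F5. Acetylation of F5 (Ac2O, pyridine) comes back to the route at 12.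

Step 9. Hot selenious acid may solvolyse the two acid-labile benzylic esters, stop at allylic alcohol 17, or touch the tiglate methyl groups. Fallback: replace the selenium ene chemistry by chlorination and N-oxide oxidation. Setting out from 16, ene-type allylic chlorination (Ca(OCl)2, CO2, CH2Cl2/H2O, 0 °C) gives (1R)-1-[(2S,3S)-3-acetoxy-2-(3-chloroprop-1-en-2-yl)-2,3-dihydro-1-benzofuran-5-yl]ethyl (2E)-2-methylbut-2-enoate F6. Oxidation of F6 with N-methylmorpholine N-oxide in MeCN at rt (Ganem/Kornblum-type) comes back to the route at 18.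

**Further compounds**

F1 | step 4 | 1-[4-[(tert-butyldimethylsilyl)oxy]-3-[(1R)-1-hydroxy-3-methylbut-2-en-1-yl]phenyl]ethanone | CC(C)=C[C@@H](O)c1cc(C(C)=O)ccc1O[Si](C)(C)C(C)(C)C
F2 | step 6 | [(2E)-3-iodo-2-methylprop-2-en-1-yl]trimethylsilane | C[Si](C)(C)C/C(C)=C/I
F3 | step 6 | rac-1-[4-[(tert-butyldimethylsilyl)oxy]-3-[(2E)-1-hydroxy-3-methyl-4-(trimethylsilyl)but-2-en-1-yl]phenyl]ethanone | C[Si](C)(C)C/C(C)=C/C(O)c1cc(C(C)=O)ccc1O[Si](C)(C)C(C)(C)C
F4 | step 6 | 1-[4-[(tert-butyldimethylsilyl)oxy]-3-[(S)-hydroxy[(2S,3R)-3-methyl-3-[(trimethylsilyl)methyl]oxiran-2-yl]methyl]phenyl]ethanone | C[Si](C)(C)C[C@]1(C)O[C@H]1[C@@H](O)c1cc(C(C)=O)ccc1O[Si](C)(C)C(C)(C)C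
F5 | step 6 | 1-[(2S,3S)-3-hydroxy-2-(prop-1-en-2-yl)-2,3-dihydro-1-benzofuran-5-yl]ethanone | C=C(C)[C@@H]1Oc2ccc(C(C)=O)cc2[C@@H]1O
F6 | step 9 | (1R)-1-[(2S,3S)-3-acetoxy-2-(3-chloroprop-1-en-2-yl)-2,3-dihydro-1-benzofuran-5-yl]ethyl (2E)-2-methylbut-2-enoate | C=C(CCl)[C@@H]1Oc2ccc([C@@H](C)OC(=O)/C(C)=C/C)cc2[C@@H]1OC(C)=O
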